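Product at 15 d is what we want from this flask, and two earlier runs bracket its loading.

| flask | substrate | free catalyst | remark | time |
|---|---|---|---|---|
| Sunday's | 0.80 M | 0.025 mol% | run made earlier |  |
| Wednesday's | 0.80 M | 0.1 mol% | run made earlier |  |
| flask | 0.80 M | 0.05 mol% |  | 15 d |

| run | time / d | product / % | substrate / % |
|---|---|---|---|
| Sunday's | 3.00 | 80.6 | 19.0 |
| Sunday's | 6.00 | 94.1 | 6.5 |
| Sunday's | 10.0 | 95.8 | 4.1 |
| Sunday's | 12.0 | 96.4 | 4.4 |
| Sunday's | 15.0 | 96.3 | 4.0 |
| Wednesday's | 3.00 | 96.0 | 4.3 |
| Wednesday's | 6.00 | 96.5 | 4.1 |
| Wednesday's | 10.0 | 95.9 | 4.1 |
| Wednesday's | 12.0 | 95.8 | 3.9 |
| Wednesday's | 15.0 | 96.0 | 4.3 |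

(scatter of a reading: 0.3 percentage points)

- at 15 d, what has stopped the reaction, if anything has (it is still moving / no working catalyst is left / forward and back rates have come level / all of the substrate has reacted)
- product at 15 d, in percent of the substrate charged

- in percentages every species weighs as the substrate in it: one spent catalyst counts as two
- the numbers in the tables scatter by 0.3 percentage points (one standard deviation)
- candidate steps: substrate + free catalyst <-> catalyst intermediate; catalyst intermediate <-> free catalyst + product; 2 catalyst intermediate -> spent catalyst
- the reaction counts as stopped when no species that holds the substrate changes by six tenths of a point or more over the second half of the time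

We build the flask up one process at a time. The forward round comes first: substrate passes through catalyst intermediate to product, and that picture ends at 100%, yet Wednesday's run still shows 96.0% product and 4.3% substrate at 15.0 d. So we add the way back, and the number drops. Wednesday's last four readings give a ratio of product to substrate of 23.4; we call it K, the plateau ratio, product over substrate with forward and back rates level, and take this figure as our reading, with the scatter of those readings, of the equilibrium constant of the overall change. Sunday's last three readings, at a quarter of Wednesday's loading, give 23.1. Product and substrate share the charge, so product stands at K/(1+K), which is 95.9% by our reckoning.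

Last we add the loss of two catalyst intermediates to spent catalyst. Its substrate does not move the number, since a loading of 0.05 mol% is small against a scatter of 0.3 percentage points. It could touch the clock, but Sunday's run reached its plateau by 10.0 d and stayed there. This flask has twice Sunday's loading, so we expect arrival near 5.00 d, sooner than 7.50 d.

The forecast says forward and back rates have come level, with 96% product: “The plateau is therefore equilibrium, with K about 24.” Its K stands a little above our 23.4.

At 15 d in the flask forward and back rates have come level, with 95.9% product and 4.1% substrate, a ratio of 23.4.

    substrate + free catalyst ⇌ catalyst intermediate (K = 4.70 M⁻¹, k = 179 M⁻¹ h⁻¹)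
    catalyst intermediate ⇌ free catalyst + product (K = 5.00 M, k = 301 h⁻¹)
    2 catalyst intermediate → spent catalyst (k = 14.1 M⁻¹ h⁻¹)

The way back holds the flask at this plateau: the run without the back reaction of free catalyst + product to catalyst intermediate reaches >99.9% product against 95.9%. Carried to the neighbour flask with 2.0 M substrate, K gives 95.9% product. That flask holds 95.9% product and 4.08% substrate at 15.0 d, a ratio of 23.5, with 45.7% of its catalyst spent.

The readings are simulated on assumed constants; the scatter is artificial.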